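I had to say whether autumn or noon ends with the greater excess of left-handed product over right-handed product, so I turned the question round: how far ahead in conversion would noon have to finish for the two to part by more than the margin?

in all of them: left-handed substrate 0.25 M; right-handed substrate 0.25 M

| run | partner | free catalyst | remark | time |
|---|---|---|---|---|
| blue | 0.375 M (fed, over 15 h) | 15 mM | run made earlier |  |
| green | 0.375 M (fed, over 15 h) | 21 mM | run made earlier |  |
| autumn | 0.375 M | 12 mM | everything together at the start | 3.0 d |
| noon | 0.375 M (fed, over 15 h) | 18 mM |  | 3.0 d |

- blue (time / h: left-handed product / %, right-handed product / %): 2.50: 0.2, 0.9; 8.00: 1.6, 1.4; 15.0: 6.1, 3.8; 20.0: 9.2, 6.2; 30.0: 15.4, 9.7; 40.0: 19.5, 12.9; 48.0: 22.9, 15.6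
- green (time / h: left-handed product / %, right-handed product / %): 2.50: 0.2, 0.2; 8.00: 2.7, 1.6; 15.0: 8.6, 4.9; 20.0: 12.9, 8.2; 30.0: 19.5, 12.4; 40.0: 24.5, 15.9; 48.0: 26.9, 18.4

(readings scatter by 0.3 percentage points)

- free catalyst is single-handed; left-handed substrate and right-handed substrate are mirror images of each other, charged as a racemate, each of them at the stated concentration
- an excess is below zero if the other one leads

1. which one finishes higher in excess of left-handed product over right-handed product ("neither" within 2 percentage points) (autumn / noon / neither)
2. excess of left-handed product over right-handed product at the end, autumn
3. excess of left-handed product over right-handed product at the end, noon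

I took the excess as the difference of the two products over their sum. From the last readings of the blue and green runs I read a mean of 1.66 for the selectivity factor: the logarithm of the fraction of left-handed substrate not turned to product, over the same logarithm for the right-handed substrate. Held fixed, it makes the excess a curve in the right-handed conversion. That curve gave 19.4% at the blue end and 18.3% at the green end, so on that curve, drawn straight between these two ends, parting by 2 percentage points needed noon ahead of autumn by about 10 points of right-handed conversion.

Next I reckoned the lead itself, treating the way the partner goes in as a small matter. Blue to green gave the right-handed conversion gained per unit of catalyst times time, and this, taken as a straight line, put noon ahead by 8.4 points. That first answer put noon at a right-handed conversion of 42.4%. Going round once more, I scaled the lead by the right-handed substrate then remaining, which cut it to 7.7 points, less than the lead required. My answer was neither.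

The forecast also said neither, with 18.5% (15.5% to 22%) for autumn and 17.4% (14.5% to 20.5%) for noon, holding that the selectivity “shows no clear dependence on partner level or catalyst loading”.

The simulation gave neither: 18.2% for autumn and 18.0% for noon.

    partner + catalyst intermediate B → free catalyst + right-handed product (k = 2.20 × 10⁻⁴ /M/s)
    partner + catalyst intermediate A → free catalyst + left-handed product (k = 0.00162 /M/s)
    free catalyst + right-handed substrate ⇌ catalyst intermediate B (K = 35.5 /M, k = 0.156 /M/s)
    partner ⇌ dormant form (K = 0.267, k = 2.21 × 10⁻⁵ /s)
    free catalyst + left-handed substrate ⇌ catalyst intermediate A (K = 8.51 /M, k = 0.0246 /M/s)

The curve, fed autumn's right-handed product, gave 18.1%. In a neighbour of autumn charged with 0.64 M of partner, right-handed product reached 33.0%, and the curve gave 11.6% against the 10.9% that flask shows. The left-handed lead in autumn exists mainly because catalyst intermediate B falls back to free catalyst and right-handed substrate: the autumn run without that reverse step ends at an excess of −93.9%.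

(All runs are simulated from invented constants; noise was put on by code.)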